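Slowness is how I want to read this flask, so I step through the ash run and watch what becomes of the substrate that leaves, not how much product piles up.

| flask | substrate | reagent | remark | time |
|---|---|---|---|---|
| ash | 14 mM | 0.80 equiv | run made earlier |  |
| oak | 20 mM | 0.80 equiv | run made earlier |  |
| elm | 31 mM | 0.80 equiv | run made earlier |  |
| maple | 14 mM | 1.6 equiv | run made earlier |  |
| west | 14 mM (fed, over 1.5 min) | 0.800 equiv | all else is in the flask from the start; the feed brings no volume worth counting | 2.0 min |
| south | 14 mM | 0.800 equiv (in portions, 5, over 1.5 min) | first portion at the start, last at 1.5 min | 2.0 min |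
| north-east | 14 mM | 0.800 equiv (fed, over 1.5 min) | all else is in the flask from the start; the feed brings no volume worth counting | 2.0 min |
| north | 14 mM | 0.800 equiv | everything together at the start | 2.0 min |

| run | time / s | target / % | side product / % |
|---|---|---|---|
| ash | 10.0 | 4.7 | 16.5 |
| ash | 15.0 | 5.7 | 20.7 |
| ash | 25.0 | 4.3 | 23.1 |
| ash | 40.0 | 8.1 | 24.2 |
| ash | 80.0 | 7.8 | 23.3 |
| oak | 15.0 | 4.2 | 17.2 |
| oak | 30.0 | 5.5 | 17.6 |
| oak | 50.0 | 4.3 | 18.2 |
| oak | 60.0 | 6.1 | 18.2 |
| oak | 80.0 | 7.9 | 19.9 |
| oak | 90.0 | 6.6 | 18.9 |
| elm | 15.0 | 4.3 | 11.7 |
| elm | 30.0 | 2.7 | 13.4 |
| elm | 50.0 | 2.9 | 13.2 |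
| elm | 60.0 | 5.1 | 11.8 |
| elm | 80.0 | 2.9 | 15.2 |
| elm | 90.0 | 4.8 | 14.8 |
| maple | 10.0 | 3.4 | 16.6 |
| maple | 25.0 | 6.6 | 18.6 |
| maple | 40.0 | 4.5 | 21.9 |
| maple | 60.0 | 5.8 | 22.4 |
| maple | 90.0 | 6.4 | 23.6 |

(standard deviation of a reading: 1 percentage point)

- percent here means substrate units held: one self-condensation product counts as two
- the numbers in the tables scatter with a standard deviation of 1 percentage point
- steps thought possible: substrate -> side product; substrate -> target; substrate + reagent -> intermediate A; intermediate A <-> intermediate B; intermediate B <-> intermediate C; 2 substrate -> self-condensation product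

* the best flask by share of target in target plus side product; "all alike" if 1.5 percentage points covers them all (west / south / north-east / north / all alike)
* share of target in target plus side product at the end, west
* share of target in target plus side product at the end, south
* share of target in target plus side product at the end, north-east
* share of target in target plus side product at the end, north

In the first instants of ash, by 10.0 s, side product reads 16.5% and target 4.7%. In the middle, at 25.0 s, side product reads 23.1%. Towards the end of ash it reads 24.2% at 40.0 s and 23.3% at 80.0 s, two readings that differ by less than their scatter of 1 percentage point.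

What is about to matter is the loss. At their last readings, target plus side product is 31.1% in ash but 19.6% in elm, less at the higher charge, which fits a route of second order in substrate, such as the self-condensation. Doubling the reagent in maple gives side product 23.6% at 90.0 s, against 23.3% at 80.0 s in ash.

Now my rule. If target and side product each form first-order from substrate and nothing else makes or takes them, then in an isothermal flask their rates keep a fixed ratio and [substrate] cancels, however the substrate is fed and whatever the other routes take. I summed each run's readings and took target over target plus side product: 22.1% in ash, 23.9% in oak, 22.1% in elm and 20.6% in maple. Their mean is the branching share, the selectivity, read as 22.2%, and I commit to it for each new flask.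

The forecast says all alike, with 22% for west, 22% for south, 22% for north-east and 22% for north: “Feeding substrate or reagent changes the yield, not the share.”

The flasks give all alike: west 23.0%, south 23.0%, north-east 23.0%, north 23.0%, a spread inside 1.5 points.

    substrate → side product (k = 0.0470 /s)
    substrate → target (k = 0.0140 /s)
    substrate + reagent → intermediate A (k = 1.10 /M/s)
    intermediate A ⇌ intermediate B (K = 0.660, k = 0.100 /s)
    intermediate B ⇌ intermediate C (K = 2.70, k = 0.00250 /s)
    2 substrate → self-condensation product (k = 12.0 /M/s)

In north, the side-product step alone has a half-life of 0.25 min and the target step alone 0.83 min, a factor of 3.36. Both half-lives are free of [substrate], and the two rate constants put the target's part at 23.0%. For north-east read at 8.0 min, 22.2% is again my figure for the share; the computed flask holds 7.69% target and a share of 23.0%.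

The data stem from a simulated flask for substances that don't exist; scatter was added.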